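In amounts, the recipes below differ in partner, while reagent stays at 1.50 equiv. Reagent goes two ways: with partner to second intermediate, and with substrate to open intermediate. Those two intermediates join to product, and reagent also pairs reversibly with product as idle adduct, which the product readings include.

| flask | substrate | partner | reagent | remark | time |
|---|---|---|---|---|---|
| birch | 0.10 M | 0.52 equiv | 1.5 equiv | run made earlier |  |
| cedar | 0.10 M | 2.1 equiv | 1.5 equiv | run made earlier |  |
| spring | 0.10 M | 0.800 equiv | 1.50 equiv |  | 3.0 h |
| midnight | 0.10 M | 1.00 equiv | 1.50 equiv |  | 3.0 h |
| dawn | 0.10 M | 1.50 equiv | 1.50 equiv |  | 3.0 h |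
| winter | 0.10 M | 2.50 equiv | 1.50 equiv |  | 3.0 h |

- birch (time / min: product / %, substrate / %): 5.00: 0, 98.3; 15.0: 0, 95.4; 25.0: 0.1, 93.4; 40.0: 0.6, 90.0; 50.0: 1.5, 88.3; 80.0: 2.2, 83.3; 90.0: 3.1, 81.7
- cedar (time / min: product / %, substrate / %): 8.00: 0.1, 98.3; 12.0: 0.2, 97.0; 15.0: 0, 96.6; 25.0: 0.3, 95.2; 40.0: 1.1, 94.1; 60.0: 2.2, 93.2; 90.0: 3.8, 91.6

(each reading ± 0.3 percentage points)

- what is said of product includes idle adduct
- steps that have been proposed: reagent + partner -> second intermediate; substrate + reagent -> open intermediate; reagent + product <-> idle adduct; open intermediate + second intermediate -> product
- the concentration of product that is asked is that of its free form alone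
- "hardly changes" means that all values lie within two and a half points (for a concentration: within two and a half percent of the largest)

- [product] (only what is free in solution) at the end for spring, midnight, dawn, winter, in this order
- the shape of the row from first to last (falls all the way / rises, then falls / rises all the way / hardly changes / falls, then rises)

The two runs seem to disagree. At 90.0 min cedar has kept 91.6% of its substrate against 81.7% in birch, so it has lost less, yet it reads more product, 3.8% against 3.1%. Substrate loss runs with reagent as well as with substrate, so the late rate of loss over the rate up to 15.0 min reads, roughly, how far reagent has fallen: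

birch, late rate from 50.0 min: 0.538

cedar, late rate from 60.0 min: 0.235

As read, reagent has fallen further in cedar. Yet 45.2% of cedar's lost substrate reads as product, against 16.9% in birch. Both readings fit the larger partner charge in cedar, 2.1 equiv against 0.52 equiv in birch: more reagent goes to second intermediate, less substrate opens, and the open intermediate that forms meets more second intermediate.

Let s be reagent charged minus partner charged, in equivalents of substrate. It is 0.980 equiv in birch and −0.600 equiv in cedar, and winter's −1.00 equiv is the reagent surplus. The other flasks follow:

spring 0.700 equiv; midnight 0.500 equiv; dawn 0 equiv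

Above zero, partner cannot claim 46.7% of spring's reagent. Below zero, reagent is the limiting reagent of the partner step, and at least 40.0% of winter's partner stays unused. On the surplus side, reagent that partner leaves can hold product as idle adduct; on the other side, partner can compete for the reagent that substrate needs. From these two pulls, this reckoning expects free product to rise up to the crossing at dawn and fall beyond it, but it gives no heights.

The forecast gives 0.0078 M, 0.0085 M, 0.0088 M and 0.0062 M, a row that rises, then falls, on the ground that “leftover reagent holds product as idle adduct”.

    reagent + partner → second intermediate (k = 15.0 M⁻¹ h⁻¹)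
    substrate + reagent → open intermediate (k = 1.30 M⁻¹ h⁻¹)
    reagent + product ⇌ idle adduct, settled at all times (K = 18.0 M⁻¹)
    open intermediate + second intermediate → product (k = 5.90 M⁻¹ h⁻¹)

The flasks give 0.00637 M, 0.00729 M, 0.00816 M and 0.00590 M, a row that rises, then falls, turning at 1.5 equiv of partner. Of spring's 11.4% product at 3.00 h, 5.06% stands as idle adduct. Spring's surplus of 0.700 equiv is 46.7% of its reagent charge, and 29.4% of that charge remains. Winter's −1.00 equiv requires 40.0% of its partner to stay unused, and 43.0% stands there with reagent at 0.297%.

The data are calculated with constants of no real substance, noise included.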